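**Retrosynthetic overview**

- The depside is cut at the aryl–oxygen bond O–C4 of ring B (methyl benzoate ring: C1 CO2Me, C2 OH, C3 CH3, C4 O-acyl, C5 CH3, C6 CH3), not at the acyl–oxygen bond. C4 lies between two methyls and para to the ester, so ring B becomes the electrophile (iodine at C4 raised to trivalent iodine) and the carboxylate of ring A (formyl ring) is the nucleophile. The crowded acyl carbon of ring A is never attacked.
- Ring A acid 4: atraric acid, then C5 formylation, dibenzylation and saponification.
- Ring B iodonium salt 14: 2,4,5-trimethylphenol, then 3,6-dibromination, benzylation, bromine–lithium exchange ortho to oxygen with ClCO2Me, a second exchange with I2, and mCPBA/TsOH oxidation with 1,3,5-trimethoxybenzene.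
- Remark on the chemistry: electrophilic iodination of the finished salicylate at C4 (meta to oxygen, para to the ester) is judged unreliable, so the halogen pattern is fixed by phenol bromination before the ester is present.
- No ring is formed in the route; both benzene rings come from the starting materials, and BCl3 removes the three benzyl ethers at the end.

Key step: step 9

**Route**

Step 1
Reactants: 1 methyl 2,4-dihydroxy-3,6-dimethylbenzoate (atraric acid)
Product: 2 methyl 5-formyl-2,4-dihydroxy-3,6-dimethylbenzoate
Conditions: Cl2CHOMe, TiCl4, CH2Cl2, 0 °C → rt; then aq. HCl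
Reagents that add atoms: dichloromethyl methyl ether, COC(Cl)Cl; water, O
Why: Rieche formylation should go to C5, the only free ring position, which is ortho to the C4 hydroxyl and para to the C2 hydroxyl, and hydrolysis of the chloro ether on work-up gives the aldehyde.

Step 2
Reactants: 2 methyl 5-formyl-2,4-dihydroxy-3,6-dimethylbenzoate
Product: 3 methyl 2,4-bis(benzyloxy)-5-formyl-3,6-dimethylbenzoate
Conditions: BnBr, K2CO3, DMF, 60 °C
Reagents that add atoms: benzyl bromide, BrCc1ccccc1
Why: Williamson ether synthesis on both phenols, which are hydrogen-bonded to a neighbouring carbonyl and therefore need warm DMF and excess benzyl bromide, while the ester and the aldehyde (no alpha hydrogen) are inert to carbonate.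

Step 3
Reactants: 3 methyl 2,4-bis(benzyloxy)-5-formyl-3,6-dimethylbenzoate
Product: 4 2,4-bis(benzyloxy)-5-formyl-3,6-dimethylbenzoic acid
Conditions: KOH, DMSO/H2O (4:1), 80 °C, argon; then aq. HCl
Reagents that add atoms: potassium hydroxide, [K+].[OH-]
Why: Saponification of a di-ortho-substituted methyl benzoate needs poorly solvated hydroxide, and the aldehyde, flanked by a methyl and a benzyloxy group and lacking an alpha hydrogen, should undergo Cannizzaro disproportionation only slowly under argon.

Step 4
Reactants: 5 2,4,5-trimethylphenol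
Product: 6 3,6-dibromo-2,4,5-trimethylphenol
Conditions: Br2 (2.1 equiv), AcOH, rt, dark
Reagents that add atoms: bromine, BrBr
Why: Electrophilic aromatic bromination should place the first bromine at C6 ortho to the hydroxyl and the second at C3, the last free position, by ipso attack para to the hydroxyl followed by acid-catalysed 1,2-shift of bromine, the classical ring bromination of blocked alkylphenols, with ionic conditions in the dark holding back side-chain bromination.

Step 5
Reactants: 6 3,6-dibromo-2,4,5-trimethylphenol
Product: 7 1-(benzyloxy)-2,5-dibromo-3,4,6-trimethylbenzene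
Conditions: BnBr, K2CO3, DMF, 50 °C
Reagents that add atoms: benzyl bromide, BrCc1ccccc1
Why: Williamson ether synthesis of an acidic ortho-bromophenol, which should alkylate cleanly on oxygen.

Step 6
Reactants: 7 1-(benzyloxy)-2,5-dibromo-3,4,6-trimethylbenzene
Product: 9 methyl 2-(benzyloxy)-4-bromo-3,5,6-trimethylbenzoate, via aryllithium 8 (not isolated)
Conditions: n-BuLi (1.05 equiv), THF, −78 °C; then ClCO2Me, −78 °C → rt
Reagents that add atoms: methyl chloroformate, COC(Cl)=O
Why: Bromine–lithium exchange should be faster at the bromine ortho to the benzyloxy group (inductive stabilisation and coordination of lithium by oxygen) than at the bromine between two methyls, and the aryllithium is acylated only once because the di-ortho-substituted ester resists a second addition.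

Step 7
Reactants: 9 methyl 2-(benzyloxy)-4-bromo-3,5,6-trimethylbenzoate
Product: 11 methyl 2-(benzyloxy)-4-iodo-3,5,6-trimethylbenzoate, via aryllithium 10 (not isolated)
Conditions: t-BuLi (2.1 equiv), THF/Et2O, −100 °C; then I2, −100 °C → rt
Reagents that add atoms: iodine, II
Why: Bromine–lithium exchange with t-BuLi at −100 °C should outrun addition to the methyl ester, which is shielded by its two ortho substituents, and iodinolysis of the aryllithium puts iodine on C4.

Step 8
Reactants: 11 methyl 2-(benzyloxy)-4-iodo-3,5,6-trimethylbenzoate; 12 1,3,5-trimethoxybenzene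
Product: 14 [3-(benzyloxy)-4-(methoxycarbonyl)-2,5,6-trimethylphenyl](2,4,6-trimethoxyphenyl)iodonium tosylate, via hydroxy(tosyloxy)iodoarene 13 (not isolated)
Conditions: mCPBA, TsOH·H2O, MeCN, 60 °C; then 1,3,5-trimethoxybenzene, 60 °C; precipitation with Et2O
Reagents that add atoms: p-toluenesulfonic acid monohydrate, Cc1ccc(cc1)S(=O)(=O)O.O
Why: One-pot oxidation of the aryl iodide to the [hydroxy(tosyloxy)iodo]arene (trivalent iodine) followed by electrophilic aromatic substitution of the very electron-rich 1,3,5-trimethoxybenzene at iodine, a sequence for which 2,6-dimethyl iodoarenes are good substrates and under which the benzyl ether should not be oxidised.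

Step 9
Reactants: 4 2,4-bis(benzyloxy)-5-formyl-3,6-dimethylbenzoic acid; 14 [3-(benzyloxy)-4-(methoxycarbonyl)-2,5,6-trimethylphenyl](2,4,6-trimethoxyphenyl)iodonium tosylate
Product: 17 tri-O-benzyl isopseudocyphellarin A, via potassium carboxylate 15 (not isolated), via iodane carboxylate 16 (not isolated)
Conditions: KOtBu (1.0 equiv), toluene, rt; then 14 (1.2 equiv), 110 °C
Reagents that add atoms: none
Why: One equivalent of KOtBu turns acid 4 into potassium carboxylate 15, which replaces tosylate on iodine of 14 to give the T-shaped trivalent iodine carboxylate 16. Ligand coupling through a three-centre transition state then joins the carboxylate oxygen to the ipso carbon C4 of ring B and releases 2-iodo-1,3,5-trimethoxybenzene (monovalent iodine), which drives the step. The closest known reaction type is the metal-free O-arylation of carboxylic acids with diaryliodonium salts, including aryl(2,4,6-trimethoxyphenyl) salts and ortho-substituted aryl groups; no ring is closed and no stereocentre is formed. The selectivity needed is transfer of the ring B aryl and not the trimethoxyphenyl group, and it is secured because ring B is the more electron-poor, 2,6-dimethyl-substituted aryl that takes the coupling position while the electron-rich trimethoxyphenyl group stays on iodine. Neither aryl group has an ortho hydrogen, so no aryne can form, and with exactly one equivalent of base no alkoxide is left to attack the aldehyde. Because the carboxylate oxygen is the nucleophile and the acyl carbon is not touched, the double ortho substitution on both partners, which slows a classical acylation, does not stand in the way.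

Step 10
Reactants: 17 tri-O-benzyl isopseudocyphellarin A
Product: 18 isopseudocyphellarin A
Conditions: BCl3, C6HMe5, CH2Cl2, −78 °C; then H2O/THF, −78 °C → rt
Reagents that add atoms: none
Why: Lewis acid debenzylation, in which BCl3 chelated between each ether oxygen and its ortho carbonyl ionises the benzyl–oxygen bond at −78 °C and pentamethylbenzene traps the benzyl cations by Friedel–Crafts alkylation, should leave the methyl ester, the depside ester and the aldehyde intact at this temperature.

**Compound list**

1 | methyl 2,4-dihydroxy-3,6-dimethylbenzoate (atraric acid) | COC(=O)c1c(C)cc(O)c(C)c1O | starting material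
2 | methyl 5-formyl-2,4-dihydroxy-3,6-dimethylbenzoate | COC(=O)c1c(C)c(C=O)c(O)c(C)c1O | intermediate
3 | methyl 2,4-bis(benzyloxy)-5-formyl-3,6-dimethylbenzoate | COC(=O)c1c(C)c(C=O)c(OCc2ccccc2)c(C)c1OCc1ccccc1 | intermediate
4 | 2,4-bis(benzyloxy)-5-formyl-3,6-dimethylbenzoic acid | O=Cc1c(C)c(C(=O)O)c(OCc2ccccc2)c(C)c1OCc1ccccc1 | intermediate
5 | 2,4,5-trimethylphenol | Oc1cc(C)c(C)cc1C | starting material
6 | 3,6-dibromo-2,4,5-trimethylphenol | Oc1c(Br)c(C)c(C)c(Br)c1C | intermediate
7 | 1-(benzyloxy)-2,5-dibromo-3,4,6-trimethylbenzene (benzyl ether of 6) | Cc1c(OCc2ccccc2)c(Br)c(C)c(C)c1Br | intermediate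
8 | [2-(benzyloxy)-4-bromo-3,5,6-trimethylphenyl]lithium | Cc1c(OCc2ccccc2)c([Li])c(C)c(C)c1Br | intermediate (not isolated)
9 | methyl 2-(benzyloxy)-4-bromo-3,5,6-trimethylbenzoate | COC(=O)c1c(C)c(C)c(Br)c(C)c1OCc1ccccc1 | intermediate
10 | [3-(benzyloxy)-4-(methoxycarbonyl)-2,5,6-trimethylphenyl]lithium | COC(=O)c1c(C)c(C)c([Li])c(C)c1OCc1ccccc1 | intermediate (not isolated)
11 | methyl 2-(benzyloxy)-4-iodo-3,5,6-trimethylbenzoate | COC(=O)c1c(C)c(C)c(I)c(C)c1OCc1ccccc1 | intermediate
12 | 1,3,5-trimethoxybenzene | COc1cc(OC)cc(OC)c1 | starting material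
13 | methyl 2-(benzyloxy)-4-[hydroxy(tosyloxy)iodo]-3,5,6-trimethylbenzoate | COC(=O)c1c(C)c(C)c(I(O)OS(=O)(=O)c2ccc(C)cc2)c(C)c1OCc1ccccc1 | intermediate (not isolated)
14 | [3-(benzyloxy)-4-(methoxycarbonyl)-2,5,6-trimethylphenyl](2,4,6-trimethoxyphenyl)iodonium tosylate | COC(=O)c1c(C)c(C)c([I+]c2c(OC)cc(OC)cc2OC)c(C)c1OCc1ccccc1.Cc1ccc(S(=O)(=O)[O-])cc1 | intermediate
15 | potassium 2,4-bis(benzyloxy)-5-formyl-3,6-dimethylbenzoate | [K+].[O-]C(=O)c1c(C)c(C=O)c(OCc2ccccc2)c(C)c1OCc1ccccc1 | intermediate (not isolated)
16 | [2,4-bis(benzyloxy)-5-formyl-3,6-dimethylbenzoyloxy][3-(benzyloxy)-4-(methoxycarbonyl)-2,5,6-trimethylphenyl](2,4,6-trimethoxyphenyl)-λ3-iodane | COC(=O)c1c(C)c(C)c(I(OC(=O)c2c(C)c(C=O)c(OCc3ccccc3)c(C)c2OCc2ccccc2)c2c(OC)cc(OC)cc2OC)c(C)c1OCc1ccccc1 | intermediate (not isolated)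
17 | tri-O-benzyl isopseudocyphellarin A (3-(benzyloxy)-4-(methoxycarbonyl)-2,5,6-trimethylphenyl 2,4-bis(benzyloxy)-5-formyl-3,6-dimethylbenzoate) | COC(=O)c1c(C)c(C)c(OC(=O)c2c(C)c(C=O)c(OCc3ccccc3)c(C)c2OCc2ccccc2)c(C)c1OCc1ccccc1 | intermediate
18 | isopseudocyphellarin A | COC(=O)c1c(C)c(C)c(OC(=O)c2c(C)c(C=O)c(O)c(C)c2O)c(C)c1O | target

**Step count and risks**

Total step count: 10. Longest linear sequence: 7 steps (steps 4 to 10, from 2,4,5-trimethylphenol); the ring A branch (steps 1 to 3) joins at step 9.

Steps most likely to fail:

1. Step 9. Ligand coupling may be slow when both the carboxylate and the transferred aryl group carry two ortho substituents, so that the trivalent iodine carboxylate is lost by homolysis or by transfer of the wrong aryl group before the O–C4 bond forms. The fallback is the classical acyl transfer with the roles reversed, which sets out from iodide 11 and returns at 17. Miyaura borylation of 11 (bis(pinacolato)diboron, Pd(OAc)2, SPhos, KOAc, dioxane, 100 °C) should give methyl 2-(benzyloxy)-3,5,6-trimethyl-4-(4,4,5,5-tetramethyl-1,3,2-dioxaborolan-2-yl)benzoate F1. Oxidation with NaBO3·4H2O in THF/H2O should give methyl 2-(benzyloxy)-4-hydroxy-3,5,6-trimethylbenzoate F2. F2 is then acylated by acid 4, activated as its mixed anhydride with trifluoroacetic anhydride in toluene at rt, to give 17; this is slower because of the hindrance but is the established way to make depsides.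

2. Step 7. Addition of t-BuLi or of the aryllithium to the methyl ester, or protonation of the hindered aryllithium before iodine arrives, may compete with the exchange. The fallback carries the carboxyl group as its lithium salt, sets out from dibromide 7 and returns at 11. n-BuLi in THF at −78 °C followed by CO2 should give 2-(benzyloxy)-4-bromo-3,5,6-trimethylbenzoic acid F3. Deprotonation with n-BuLi (1 equiv), exchange with t-BuLi (2 equiv) at −78 °C and quenching with I2 should give 2-(benzyloxy)-4-iodo-3,5,6-trimethylbenzoic acid F4. Alkylation of the carboxylate with MeI and K2CO3 in DMF then gives 11.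

3. Step 3. Under the hot hydroxide conditions that the hindered ester needs, the aldehyde may be lost by Cannizzaro disproportionation or air oxidation, or the hydrolysis may stop short. The fallback masks the aldehyde, sets out from 3 and returns at 4. Ethylene glycol and TsOH in toluene with removal of water should give methyl 2,4-bis(benzyloxy)-5-(1,3-dioxolan-2-yl)-3,6-dimethylbenzoate F5. KOH in DMSO/H2O at 90 °C should give 2,4-bis(benzyloxy)-5-(1,3-dioxolan-2-yl)-3,6-dimethylbenzoic acid F6. Aqueous HCl in THF at rt then frees the aldehyde and gives 4.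

**Further compounds**

F1 | step 9 | methyl 2-(benzyloxy)-3,5,6-trimethyl-4-(4,4,5,5-tetramethyl-1,3,2-dioxaborolan-2-yl)benzoate | COC(=O)c1c(C)c(C)c(B2OC(C)(C)C(C)(C)O2)c(C)c1OCc1ccccc1
F2 | step 9 | methyl 2-(benzyloxy)-4-hydroxy-3,5,6-trimethylbenzoate | COC(=O)c1c(C)c(C)c(O)c(C)c1OCc1ccccc1
F3 | step 7 | 2-(benzyloxy)-4-bromo-3,5,6-trimethylbenzoic acid | OC(=O)c1c(C)c(C)c(Br)c(C)c1OCc1ccccc1
F4 | step 7 | 2-(benzyloxy)-4-iodo-3,5,6-trimethylbenzoic acid | OC(=O)c1c(C)c(C)c(I)c(C)c1OCc1ccccc1
F5 | step 3 | methyl 2,4-bis(benzyloxy)-5-(1,3-dioxolan-2-yl)-3,6-dimethylbenzoate | COC(=O)c1c(C)c(C2OCCO2)c(OCc2ccccc2)c(C)c1OCc1ccccc1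
F6 | step 3 | 2,4-bis(benzyloxy)-5-(1,3-dioxolan-2-yl)-3,6-dimethylbenzoic acid | OC(=O)c1c(C)c(C2OCCO2)c(OCc2ccccc2)c(C)c1OCc1ccccc1
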